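In this closed, stirred vessel the free catalyst and the reagent turned a racemate of left-handed and right-handed substrate into the two products, while the racemization catalyst exchanged the two substrates.

| setting | spring | winter | flask |
|---|---|---|---|
| left-handed substrate | 0.20 M | 0.20 M | 0.20 M |
| right-handed substrate | 0.20 M | 0.20 M | 0.20 M |
| reagent | 0.50 M | 0.50 M | 0.500 M |
| free catalyst | 7 mM | 4.7 mM | 7.0 mM |
| racemization catalyst | 1 mM | 1 mM | 1.0 mM |
| impurity | 0.40 mM | 0.40 mM | 0.40 mM |
| remark | the very flask that is asked about, followed so far | run made earlier |  |
| time |  |  | 8.0 d |

- spring (time / d: left-handed product / %, right-handed product / %): 0.250: 11.0, 5.2; 0.500: 17.6, 12.0; 0.833: 23.7, 14.7; 1.67: 34.4, 22.8; 3.00: 38.3, 26.2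
- winter (time / d: left-handed product / %, right-handed product / %): 0.625: 16.4, 7.8; 2.08: 29.6, 20.5; 4.00: 38.3, 25.4; 6.00: 40.6, 30.8; 8.00: 43.3, 31.4

(readings scatter by 1 percentage point)

- free catalyst is single-handed; left-handed substrate and right-handed substrate are mirror images of each other, charged as a racemate, each of them at the stated concentration
- the earlier runs were read with a standard deviation of 1 percentage point
- an excess is the difference of the two amounts in percent of their sum
- an excess is below zero if the other one leads

- left-handed product and right-handed product together, in percent of the left-handed substrate and right-handed substrate charged together, at 8.0 d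
- excess of left-handed product over right-handed product in the product at 8.0 d
- whether the exchange between left-handed substrate and right-handed substrate keeps pace with the reaction: how far the product's excess at 8.0 d gets from its value without exchange to its value with instant exchange (above 80% keeps pace, below 20% hardly takes part, else lags behind)

I took as zero of the scale a catalyst with no preference, which gives a factor of 1 and a product without excess. The winter run at 8.00 d read 2.03 for the selectivity factor, the logarithm of the fraction left of the left-handed substrate over that of the right-handed substrate, each counted on its own half. So the left-handed rest is the right-handed rest raised to this factor, and one rest gives the excess.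

Then I turned the settings by hand. More free catalyst should quicken both hands alike, and indeed spring, with 7 mM against 4.7 mM, read 1.96 at 3.00 d. Reagent, at 0.50 M in both runs, I expected to move a flask along that line without changing the factor. Instant exchange keeps the substrates equal, so the excess stays at the factor less one over the factor plus one, and with my factor, itself a single late reading with the scatter of the runs, I reckoned this at 34.0%; but spring's excess read 18.8% at 3.00 d, so I gave the exchange little weight.

Winter's right-handed logarithm grew by 0.280 between 4.00 d and 8.00 d. Stretching the clock by the catalyst ratio, I reckoned a right-handed rest of 31.7% and a left-handed rest of 9.67%, hence 79.3% and an excess of 13.9%. The forecast, from its own fitted curve, said 80%, 14% and hardly takes part: “exchange is hardly visible”.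

The flask gave 79.4% and 13.8%, and its excess got 11% of the way to instant exchange, so the exchange hardly takes part.

    reagent + free catalyst + left-handed substrate → free catalyst + left-handed product (k = 13.3 L² mol⁻² h⁻¹)
    reagent + free catalyst + right-handed substrate → free catalyst + right-handed product (k = 7.32 L² mol⁻² h⁻¹)
    left-handed substrate + racemization catalyst ⇌ right-handed substrate + racemization catalyst, rate k3*[racemization catalyst]*[left-handed substrate] forward; the back reaction follows from the equilibrium constant (k = 21.6 L mol⁻¹ h⁻¹)
    racemization catalyst → spent catalyst A (k = 0.0639 h⁻¹)
    2 free catalyst → spent catalyst B (k = 1.22 L mol⁻¹ h⁻¹)
    racemization catalyst + impurity → spent catalyst C (k = 21500 L mol⁻¹ h⁻¹)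

At 0.734 d the racemization catalyst had a half-life of 0.45 d by its decay to spent catalyst A, shorter than the 2.1 d of the right-handed substrate in its reaction. By 4.00 d the flask held 0.130% of that catalyst. With 2.03, this flask's right-handed rest of 29% gives an excess of 13.0%. The neighbour with 0.12 M of reagent, at 80%, gives 29.1%, and it stood at 25.6%.

(The readings were generated by integration with made-up constants; scatter was added.)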